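## Retrosynthetic overview

1. Labels: C1 is the ring carbon bearing the carboxyl, C2 the enol carbon, C4 bears the isopropenyl group, C6 bears the side chain. Cα, Cβ and Cγ are the γ-lactone carbons, Cδ is the ring CH2, and Cq is the quaternary carbinol carbon. The plan rests on the Cγ(H)(O)–CδH2 pair inside the nine-membered ring C1–C(=O)–O–Cq–Cδ–Cγ–Cβ–Cα–C6. This pair lies between two oxygen-bearing carbons (Cq and Cβ), so it is treated as a Z-Cγ=Cδ alkene built from two vinyl groups.
2. The bridging γ-lactone (O–C(=O)–Cα–Cβ–Cγ) is taken back to a Cα tert-butyl ester plus that alkene (iodolactonisation, then stannane). The alkene is cut by ring-closing metathesis to diene 29.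
3. Diene 29 is cut at three bonds: the ester C–O (acylketene plus tertiary vinyl carbinol 9), Cα–Cβ (titanium syn-aldol with acrolein), and C6–Cα (Mukaiyama–Michael addition to keto-enoate 19).
4. Keto-enoate 19 comes from (S)-perillic acid by oxygenation at C2 and transposition of the alkene to C1=C6. Carbinol 9 comes from (R)-linalool, whose prenyl arm must lose four carbons, which takes two successive ozonolyses.
5. Ring order: cyclohexene (chiral pool), then the nine-membered lactone (step 17), then the bridging γ-lactone (step 18).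

Key step: step 17

Assumption: β-keto esters 17, 26 and 28 and the target are written as their chelated enol tautomers, which is the form drawn for the target. TBS = tert-butyldimethylsilyl.

## Route

Step 1
Reactants: 1 (R)-(−)-linalool
Product: 3 (5R)-5-ethenyl-5-methyloxolan-2-ol (lactol; anomer mixture), via hydroxy-aldehyde 2 (not isolated)
Conditions: O3, CH2Cl2–MeOH, −78 °C (Sudan III end point); Me2S, −78 °C → rt
Reagents that add atoms: ozone, [O-][O+]=O
Why: Chemoselective ozonolysis, in which the electron-rich trisubstituted alkene reacts far faster than the vinyl group deactivated by the allylic oxygen, after which the γ-hydroxy aldehyde closes to the lactol and the carbinol centre is untouched.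

Step 2
Reactants: 3 (5R)-5-ethenyl-5-methyloxolan-2-ol
Product: 5 (2R)-2-ethenyl-2-methyl-2,3-dihydrofuran, via lactol mesylate 4 (not isolated)
Conditions: MsCl, Et3N, CH2Cl2, 0 °C → reflux
Reagents that add atoms: methanesulfonyl chloride, CS(=O)(=O)Cl (in 4 only)
Why: Mesylation–elimination of a lactol (glycal-type enol ether synthesis) under basic conditions, which turns the one surplus chain carbon left by step 1 into an enol ether carbon that can be cut off.

Step 3
Reactants: 5 (2R)-2-ethenyl-2-methyl-2,3-dihydrofuran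
Product: 6 (3R)-3-methyl-1-oxopent-4-en-3-yl formate
Conditions: O3 (1 equiv), CH2Cl2, −78 °C; Me2S, −78 °C → rt
Reagents that add atoms: ozone, [O-][O+]=O
Why: Second chemoselective ozonolysis, since the cyclic enol ether is much more reactive toward ozone than the vinyl group, and the cleavage leaves the surplus carbon as an O-formyl group that also masks the tertiary alcohol.

Step 4
Reactants: 6 (3R)-3-methyl-1-oxopent-4-en-3-yl formate
Product: 7 (3R)-3-(formyloxy)-3-methylpent-4-enoic acid
Conditions: NaClO2, NaH2PO4, 2-methylbut-2-ene, t-BuOH–H2O, 0 °C → rt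
Reagents that add atoms: sodium chlorite, [Na+].[O-]Cl=O
Why: Pinnick oxidation at buffered, weakly acidic pH converts the aldehyde to the acid without E1cB loss of the β-formyloxy group, and the scavenger keeps hypochlorous acid away from the vinyl group.

Step 5
Reactants: 7 (3R)-3-(formyloxy)-3-methylpent-4-enoic acid
Product: 9 methyl (3R)-3-hydroxy-3-methylpent-4-enoate, via formate ester 8 (not isolated)
Conditions: TMSCHN2, PhMe–MeOH, 0 °C; then KHCO3 (cat.), MeOH, 0 °C
Reagents that add atoms: (trimethylsilyl)diazomethane, C[Si](C)(C)C=[N+]=[N-]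
Why: Diazoalkane esterification followed by base-catalysed transesterification of the formate, which is fast enough under bicarbonate that neither β-elimination nor retro-aldol cleavage of the tertiary carbinol should compete.

Step 6
Reactants: 10 tert-butyl acetate
Product: 12 tert-butyl[(1-tert-butoxyethenyl)oxy]dimethylsilane, via lithium enolate 11 (not isolated)
Conditions: LDA, THF, −78 °C; TBSCl, DMPU, −78 °C → rt
Reagents that add atoms: tert-butyldimethylsilyl chloride, CC(C)(C)[Si](C)(C)Cl; lithium diisopropylamide, [Li+].CC(C)[N-]C(C)C (lithium of 11 only)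
Why: O-silylation of an ester enolate in a dipolar cosolvent is the standard preparation of a ketene silyl acetal.

Step 7
Reactants: 13 (S)-(−)-perillic acid
Product: 14 tert-butyl (4S)-4-(prop-1-en-2-yl)cyclohex-1-ene-1-carboxylate
Conditions: Me2NCH(Ot-Bu)2, PhMe, 80 °C
Reagents that add atoms: N,N-dimethylformamide di-tert-butyl acetal, CN(C)C(OC(C)(C)C)OC(C)(C)C
Why: Alkylative esterification with a formamide acetal is neutral, so the acid-sensitive isopropenyl group and the C4 centre are not disturbed.

Step 8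
Reactants: 14 tert-butyl (4S)-4-(prop-1-en-2-yl)cyclohex-1-ene-1-carboxylate
Product: 16 tert-butyl (4S)-2-hydroxy-4-(prop-1-en-2-yl)cyclohexane-1-carboxylate (C1/C2 diastereomer mixture), via boronate 15 (not isolated)
Conditions: B2pin2, CuCl (5 mol %), DPEphos (5 mol %), NaOt-Bu (10 mol %), MeOH (2 equiv), THF, rt; then NaBO3·4H2O, THF–H2O, rt
Reagents that add atoms: bis(pinacolato)diboron, CC1(C)OB(OC1(C)C)B1OC(C)(C)C(C)(C)O1 (boron of 15 only); sodium perborate, [Na+].[O-]OB=O (oxygen of 16)
Why: Copper-catalysed conjugate borylation touches only the electron-poor enoate and not the isopropenyl group, the C–B oxidation places oxygen on C2, and the two new centres are erased in steps 9 and 10.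

Step 9
Reactants: 16 tert-butyl (4S)-2-hydroxy-4-(prop-1-en-2-yl)cyclohexane-1-carboxylate
Product: 17 tert-butyl (4S)-2-hydroxy-4-(prop-1-en-2-yl)cyclohex-1-ene-1-carboxylate (enol of the β-keto ester)
Conditions: DMP, CH2Cl2, 0 °C → rt
Reagents that add atoms: none
Why: Dess–Martin oxidation of a β-hydroxy ester to the β-keto ester is mild, does not affect alkenes, and converges all diastereomers of 16 to one compound.

Step 10
Reactants: 17 tert-butyl (4S)-2-hydroxy-4-(prop-1-en-2-yl)cyclohex-1-ene-1-carboxylate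
Product: 19 tert-butyl (4S)-6-oxo-4-(prop-1-en-2-yl)cyclohex-1-ene-1-carboxylate (route labels: C2 ketone; C1=C6 alkene), via selenide 18 (not isolated)
Conditions: PhSeCl, pyridine, CH2Cl2, 0 °C; then 30% H2O2, 0 °C
Reagents that add atoms: phenylselenenyl chloride, Cl[Se]c1ccccc1 (in 18 only)
Why: α-Selenenylation of the enol at C1 followed by selenoxide syn-elimination, which can only take a hydrogen from C6 because C2 is a carbonyl carbon, gives the doubly activated keto-enoate, and the pyridine complex tempers addition of the selenium electrophile to the isopropenyl group.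

Step 11
Reactants: 19 tert-butyl (4S)-6-oxo-4-(prop-1-en-2-yl)cyclohex-1-ene-1-carboxylate; 12 tert-butyl[(1-tert-butoxyethenyl)oxy]dimethylsilane
Product: 20 tert-butyl (4S,6R)-6-(2-tert-butoxy-2-oxoethyl)-2-(TBSO)-4-(prop-1-en-2-yl)cyclohex-1-ene-1-carboxylate
Conditions: 12 (1.3 equiv), TBSOTf (10 mol %), CH2Cl2, −78 °C; Et3N quench
Reagents that add atoms: none
Why: Silyl-triflate-catalysed Mukaiyama–Michael addition with silyl transfer to the ketone oxygen, in which stereoelectronically favoured axial attack on the half-chair anti to the equatorial C4 isopropenyl group sets C6 trans to C4 (as in conjugate additions to carvone), and the β-keto ester emerges already masked as its TBS enol ether.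

Step 12
Reactants: 20 tert-butyl (4S,6R)-6-(2-tert-butoxy-2-oxoethyl)-2-(TBSO)-4-(prop-1-en-2-yl)cyclohex-1-ene-1-carboxylate; 21 acrolein
Product: 24 tert-butyl (4S,6R)-6-[(2S,3R)-1-tert-butoxy-3-hydroxy-1-oxopent-4-en-2-yl]-2-(TBSO)-4-(prop-1-en-2-yl)cyclohex-1-ene-1-carboxylate, via lithium enolate 22 (not isolated), via titanium enolate 23 (not isolated)
Conditions: LDA, THF–DMPU, −78 °C; ClTi(Oi-Pr)3, −78 → −40 °C; acrolein, −78 °C
Reagents that add atoms: chlorotitanium triisopropoxide, CC(C)O[Ti](Cl)(OC(C)C)OC(C)C (in 23 only); lithium diisopropylamide, [Li+].CC(C)[N-]C(C)C (lithium of 22 only)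
Why: Titanium aldol addition through a closed Zimmerman–Traxler chair, where kinetic deprotonation of the CH2CO2t-Bu group in THF–DMPU gives the Z(O)-enolate (the enol ether shields the β-keto ester and rules out retro-Michael cleavage) so that Cα and Cβ come out syn, while allylic 1,3-strain turns C6–H into the enolate plane and acrolein reaches Cα from the C5H2 side, away from the fully substituted C1, giving Cα (S) and Cβ (R).

Step 13
Reactants: 24 syn-aldol adduct
Product: 25 tert-butyl (4S,6R)-6-[(2S,3R)-1-tert-butoxy-3-(TBSO)-1-oxopent-4-en-2-yl]-2-(TBSO)-4-(prop-1-en-2-yl)cyclohex-1-ene-1-carboxylate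
Conditions: TBSOTf, 2,6-lutidine, CH2Cl2, −78 → 0 °C
Reagents that add atoms: tert-butyldimethylsilyl triflate, CC(C)(C)[Si](C)(C)OS(=O)(=O)C(F)(F)F
Why: Silylation of the secondary allylic alcohol under non-nucleophilic basic conditions avoids retro-aldol cleavage and caps the hydroxyl that would otherwise intercept the acylketene of step 15 as a six-membered lactone.

Step 14
Reactants: 25 bis-TBS di-tert-butyl ester
Product: 26 tert-butyl (4S,6R)-6-[(2S,3R)-1-tert-butoxy-3-(TBSO)-1-oxopent-4-en-2-yl]-2-hydroxy-4-(prop-1-en-2-yl)cyclohex-1-ene-1-carboxylate (enol of the β-keto ester)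
Conditions: TBAF (1.0 equiv), AcOH (1.2 equiv), THF, 0 °C
Reagents that add atoms: none
Why: Selective desilylation, because the β-silyloxy enoate is a vinylogous silyl ester and is cleaved by buffered fluoride far faster than the secondary alkyl TBS ether.

Step 15
Reactants: 26 free β-keto tert-butyl ester; 9 methyl (3R)-3-hydroxy-3-methylpent-4-enoate
Product: 28 (3R)-1-methoxy-3-methyl-1-oxopent-4-en-3-yl (4S,6R)-6-[(2S,3R)-1-tert-butoxy-3-(TBSO)-1-oxopent-4-en-2-yl]-2-hydroxy-4-(prop-1-en-2-yl)cyclohex-1-ene-1-carboxylate, via acylketene 27 (not isolated)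
Conditions: 9 (2 equiv), PhMe, 110 °C, 4 Å MS (t-BuOH removed)
Reagents that add atoms: none
Why: Acylketene transesterification, in which the enolised tert-butyl β-keto ester loses tert-butanol on heating and the unhindered ketene carbon is captured by the tertiary alcohol where ordinary acylation would fail, while the plain Cα tert-butyl ester is inert at this temperature, which also stays well below that of a thermal Carroll rearrangement, and any minor enantiomer of 9 is removed here as a diastereomer.

Step 16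
Reactants: 28 tertiary allylic β-keto ester
Product: 29 (3R)-1-methoxy-3-methyl-1-oxopent-4-en-3-yl (4S,6R)-6-[(2S,3R)-1-tert-butoxy-3-(TBSO)-1-oxopent-4-en-2-yl]-2-(TBSO)-4-(prop-1-en-2-yl)cyclohex-1-ene-1-carboxylate (metathesis diene)
Conditions: TBSOTf, Et3N, CH2Cl2, 0 °C
Reagents that add atoms: tert-butyldimethylsilyl triflate, CC(C)(C)[Si](C)(C)OS(=O)(=O)C(F)(F)F
Why: Soft-enolisation O-silylation of the β-keto ester gives the only possible (endocyclic) enol ether and removes the acidic, chelating 1,3-dicarbonyl unit before the ruthenium step.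

Step 17
Reactants: 29 metathesis diene
Product: 30 nine-membered (Z)-Cγ=Cδ ene-lactone fused to the cyclohexene at C1/C6 (C4 S; C6 R; Cα S bearing CO2t-Bu; Cβ R bearing OTBS; Cq R bearing CH3 and CH2CO2Me; C2 OTBS)
Conditions: Hoveyda–Grubbs II (10 mol %, in portions), 1,4-benzoquinone (10 mol %), PhMe (1 mM), 80 °C, Ar sparge
Reagents that add atoms: none
Why: Ring-closing olefin metathesis through ruthenacyclobutanes: the catalyst first exchanges with the less hindered Cβ vinyl group, the resulting Cγ alkylidene adds [2+2] to the Cq vinyl group, and cycloreversion forms Cγ=Cδ and releases ethene, whose removal by sparging makes the closure irreversible. The closest known reaction type is high-dilution RCM of dienes with allylic oxygen substituents to nine-membered unsaturated lactones. One ring is closed, C1–C(=O)–O–Cq–Cδ=Cγ–Cβ–Cα–C6, by end-to-end union of two terminal vinyl groups, and closure is helped because C1 and C6 hold both chains on adjacent positions of the cyclohexene and Cq is fully substituted (gem-dialkyl effect). No stereocentre is formed, and the only new stereo-element is the alkene geometry, which the strain of an E-alkene in this fused nine-membered ring restricts to Z. Site selectivity among four C=C bonds is needed: the tetrasubstituted C1=C2 enol ether is inert, and the 1,1-disubstituted isopropenyl group is a slow partner that stands trans-1,3 to the side chain, so any ring through it would be an impossible trans-bridged bicycle. The enol silyl ether also prevents chelation of ruthenium by a β-keto ester and blocks [3,3] (Carroll) rearrangement of the tertiary allylic ester at 80 °C.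

Step 18
Reactants: 30 nine-membered (Z)-ene-lactone
Product: 31 iodolactone (γ-lactone bridging Cα and Cγ; C4 S; C6 R; Cα S; Cβ S; Cγ S; Cδ R bearing iodine; Cq R; both TBS groups retained)
Conditions: I2 (3 equiv), NaHCO3, MeCN, 0 °C → rt, dark
Reagents that add atoms: iodine, II
Why: Iodolactonisation of a γ,δ-unsaturated tert-butyl ester, in which reversible iodonium formation becomes productive only at Cγ=Cδ, where the ester carbonyl oxygen is placed for 5-exo anti attack at Cγ (Cδ is neopentyl) with loss of the tert-butyl group as isobutene, and Cγ is set because a five-membered lactone can bridge Cα and Cγ of the nine-membered ring only in a cis sense, so oxygen arrives on the face that carries the Cα carboxyl.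

Step 19
Reactants: 31 iodolactone
Product: 32 bis-TBS ether of the target (C4 S; C6 R; Cα S; Cβ S; Cγ R; Cq S)
Conditions: Bu3SnH (3 equiv, 0.2 M), Et3B (cat.), air, PhMe, 0 °C
Reagents that add atoms: none
Why: Radical-chain dehalogenation of a secondary iodide, run cold and at high stannane concentration so that hydrogen transfer outruns a 1,2-acyloxy (Surzur–Tanner) shift or transannular addition, converts Cδ into the ring CH2 without touching any other centre.

Step 20
Reactants: 32 bis-TBS ether of the target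
Product: 33 CNP0302642.1 (target)
Conditions: HF·pyridine, pyridine, THF, 0 °C → rt
Reagents that add atoms: none
Why: Fluoride-mediated global desilylation in a weakly acidic medium frees the C2 enol and the Cβ hydroxyl without the base-induced β-elimination, retro-Claisen cleavage or translactonisation that a basic fluoride source could trigger.

## Compound list

1 | (R)-(−)-linalool | C=C[C@](C)(O)CCC=C(C)C | starting material
2 | (4R)-4-hydroxy-4-methylhex-5-enal | C=C[C@](C)(O)CCC=O | intermediate
3 | (5R)-5-ethenyl-5-methyloxolan-2-ol | C=C[C@@]1(C)CCC(O)O1 | intermediate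
4 | (5R)-5-ethenyl-5-methyloxolan-2-yl methanesulfonate | C=C[C@@]1(C)CCC(OS(C)(=O)=O)O1 | intermediate
5 | (2R)-2-ethenyl-2-methyl-2,3-dihydrofuran | C=C[C@@]1(C)CC=CO1 | intermediate
6 | (3R)-3-methyl-1-oxopent-4-en-3-yl formate | O=CO[C@](C)(CC=O)C=C | intermediate
7 | (3R)-3-(formyloxy)-3-methylpent-4-enoic acid | O=CO[C@](C)(CC(=O)O)C=C | intermediate
8 | methyl (3R)-3-(formyloxy)-3-methylpent-4-enoate | O=CO[C@](C)(CC(=O)OC)C=C | intermediate
9 | methyl (3R)-3-hydroxy-3-methylpent-4-enoate | O[C@](C)(CC(=O)OC)C=C | intermediate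
10 | tert-butyl acetate | CC(=O)OC(C)(C)C | starting material
11 | lithium enolate of tert-butyl acetate | [Li+].C=C([O-])OC(C)(C)C | intermediate
12 | tert-butyl[(1-tert-butoxyethenyl)oxy]dimethylsilane | C=C(OC(C)(C)C)O[Si](C)(C)C(C)(C)C | intermediate
13 | (S)-(−)-perillic acid | C=C(C)[C@@H]1CC=C(C(=O)O)CC1 | starting material
14 | tert-butyl (4S)-4-(prop-1-en-2-yl)cyclohex-1-ene-1-carboxylate | C=C(C)[C@@H]1CC=C(C(=O)OC(C)(C)C)CC1 | intermediate
15 | tert-butyl (4S)-2-(pinacolboryl)-4-(prop-1-en-2-yl)cyclohexane-1-carboxylate (C1/C2 mixture) | C=C(C)[C@@H]1CC(B2OC(C)(C)C(C)(C)O2)C(C(=O)OC(C)(C)C)CC1 | intermediate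
16 | tert-butyl (4S)-2-hydroxy-4-(prop-1-en-2-yl)cyclohexane-1-carboxylate (C1/C2 mixture) | C=C(C)[C@@H]1CC(O)C(C(=O)OC(C)(C)C)CC1 | intermediate
17 | tert-butyl (4S)-2-hydroxy-4-(prop-1-en-2-yl)cyclohex-1-ene-1-carboxylate (enol of the β-keto ester) | C=C(C)[C@@H]1CC(O)=C(C(=O)OC(C)(C)C)CC1 | intermediate
18 | tert-butyl (4S)-2-oxo-1-(phenylselanyl)-4-(prop-1-en-2-yl)cyclohexane-1-carboxylate (C1 mixture) | C=C(C)[C@@H]1CC(=O)C([Se]c2ccccc2)(C(=O)OC(C)(C)C)CC1 | intermediate
19 | tert-butyl (4S)-6-oxo-4-(prop-1-en-2-yl)cyclohex-1-ene-1-carboxylate | C=C(C)[C@@H]1CC(=O)C(C(=O)OC(C)(C)C)=CC1 | intermediate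
20 | tert-butyl (4S,6R)-6-(2-tert-butoxy-2-oxoethyl)-2-(TBSO)-4-(prop-1-en-2-yl)cyclohex-1-ene-1-carboxylate | C=C(C)[C@@H]1CC(O[Si](C)(C)C(C)(C)C)=C(C(=O)OC(C)(C)C)[C@@H](CC(=O)OC(C)(C)C)C1 | intermediate
21 | acrolein | C=CC=O | starting material
22 | Z(O)-lithium enolate of 20 (O–Li cis to C6) | C=C(C)[C@@H]1CC(O[Si](C)(C)C(C)(C)C)=C(C(=O)OC(C)(C)C)[C@@H](/C=C(\[O-])OC(C)(C)C)C1.[Li+] | intermediate
23 | Z(O)-triisopropoxytitanium enolate of 20 | C=C(C)[C@@H]1CC(O[Si](C)(C)C(C)(C)C)=C(C(=O)OC(C)(C)C)[C@@H](/C=C(\O[Ti](OC(C)C)(OC(C)C)OC(C)C)OC(C)(C)C)C1 | intermediate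
24 | syn-aldol adduct (C4 S, C6 R, Cα S, Cβ R; free Cβ–OH) | C=C(C)[C@@H]1CC(O[Si](C)(C)C(C)(C)C)=C(C(=O)OC(C)(C)C)[C@@H]([C@H](C(=O)OC(C)(C)C)[C@H](O)C=C)C1 | intermediate
25 | bis-TBS di-tert-butyl ester | C=C(C)[C@@H]1CC(O[Si](C)(C)C(C)(C)C)=C(C(=O)OC(C)(C)C)[C@@H]([C@H](C(=O)OC(C)(C)C)[C@H](O[Si](C)(C)C(C)(C)C)C=C)C1 | intermediate
26 | free β-keto tert-butyl ester (enol), Cβ–OTBS | C=C(C)[C@@H]1CC(O)=C(C(=O)OC(C)(C)C)[C@@H]([C@H](C(=O)OC(C)(C)C)[C@H](O[Si](C)(C)C(C)(C)C)C=C)C1 | intermediate
27 | acylketene: tert-butyl (2S,3R)-3-(TBSO)-2-[(1R,5S)-3-oxo-2-(oxomethylidene)-5-(prop-1-en-2-yl)cyclohexyl]pent-4-enoate | C=C(C)[C@@H]1CC(=O)C(=C=O)[C@@H]([C@H](C(=O)OC(C)(C)C)[C@H](O[Si](C)(C)C(C)(C)C)C=C)C1 | intermediate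
28 | tertiary allylic β-keto ester (enol) of 9 | C=C(C)[C@@H]1CC(O)=C(C(=O)O[C@](C)(CC(=O)OC)C=C)[C@@H]([C@H](C(=O)OC(C)(C)C)[C@H](O[Si](C)(C)C(C)(C)C)C=C)C1 | intermediate
29 | metathesis diene (C4 S, C6 R, Cα S, Cβ R, Cq R) | C=C(C)[C@@H]1CC(O[Si](C)(C)C(C)(C)C)=C(C(=O)O[C@](C)(CC(=O)OC)C=C)[C@@H]([C@H](C(=O)OC(C)(C)C)[C@H](O[Si](C)(C)C(C)(C)C)C=C)C1 | intermediate
30 | nine-membered (Z)-ene-lactone | C=C(C)[C@@H]1CC(O[Si](C)(C)C(C)(C)C)=C2C(=O)O[C@](C)(CC(=O)OC)/C=C\[C@@H](O[Si](C)(C)C(C)(C)C)[C@@H](C(=O)OC(C)(C)C)[C@H]2C1 | intermediate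
31 | Cδ-iodo γ-lactone | C=C(C)[C@@H]1CC(O[Si](C)(C)C(C)(C)C)=C2C(=O)O[C@](C)(CC(=O)OC)[C@H](I)[C@H]3OC(=O)[C@H]([C@@H]3O[Si](C)(C)C(C)(C)C)[C@H]2C1 | intermediate
32 | bis-TBS ether of the target | C=C(C)[C@@H]1CC(O[Si](C)(C)C(C)(C)C)=C2C(=O)O[C@](C)(CC(=O)OC)C[C@H]3OC(=O)[C@H]([C@@H]3O[Si](C)(C)C(C)(C)C)[C@H]2C1 | intermediate
33 | CNP0302642.1 | C=C(C)[C@@H]1CC(O)=C2C(=O)O[C@](C)(CC(=O)OC)C[C@H]3OC(=O)[C@H]([C@@H]3O)[C@H]2C1 | target

## Step count and risks

Total step count: 20. Longest linear sequence: 14 (steps 7–20, from 13). Fragment 9 takes 5 steps and joins at step 15. Reagent 12 takes 1 step and joins at step 11.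

**Step 17.**
- Risk: intermolecular metathesis (oligomerisation) may outrun closure, or the catalyst may stall. Both vinyl groups sit on branched carbons, the Cγ alkylidene can be held by chelation to the Cα ester carbonyl, and the nine-membered ring carries transannular strain.
- Idea of the fallback: it still forms Cγ=Cδ by metathesis, but in an easy seven-membered ring, and it closes the nine-membered ring at the ester C–O bond instead.
- Route: it sets out from 24 and 9. Carbinol 9 is silylated with excess Ph2SiCl2/Et3N to the chlorosilyl ether F1. After removal of surplus dichlorosilane, F1 is joined to the Cβ hydroxyl of 24 (imidazole, DMF) to give the mixed diphenylsilaketal F2. Silicon-tethered RCM (Grubbs II, CH2Cl2, reflux) gives the dioxasilepine F3, whose ring size enforces the Z-alkene. HF·pyridine removes the tether and the enol silyl group to give the ene-diol F4. TBSCl/imidazole silylates only the secondary allylic hydroxyl to give the tertiary carbinol F5. Thermolysis at high dilution (PhMe, 110 °C) forms the acylketene F6, which the tertiary hydroxyl captures within the molecule to give the β-keto lactone F7. TBSOTf/Et3N then returns to the route at 30.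

**Step 18.**
- Risk: iodine may be consumed by attack at the isopropenyl group or at C1 of the silyl enol ether. Alternatively the ring alkene, deactivated by two allylic C–O bonds, may not react with the weakly nucleophilic ester. Iodination at C1 would be undone by the stannane of step 19.
- Idea of the fallback: it changes both partners, using a free carboxyl nucleophile and a selenium electrophile. Addition of that electrophile to bystander alkenes is reversible, so the irreversible lactone acts as the sink.
- Route: it sets out from 30. TMSOTf/2,6-lutidine followed by pH 7 buffer cleaves the tert-butyl ester to the carboxylic acid F8. PhSeCl, Et3N, CH2Cl2, −78 °C gives the phenylselenolactone F9. Bu3SnH/AIBN cleaves the C–Se bond and returns to the route at 32.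

**Step 12.**
- Risk: syn/anti control may erode in the aldol transition state with the small aldehyde, or deprotonation at C3 of the β-silyloxy enoate may compete.
- Idea of the fallback: it separates the two centres. Cα still comes from the A(1,3)-controlled C–C bond formation, and Cβ comes from hydride delivery.
- Route: it sets out from 20. A plain lithium aldol with 21, run without regard to Cβ, gives the carbinol mixture F10. DMP oxidation converges it to the vinyl ketone F11. Zn(BH4)2 (Et2O, −78 °C) reduces the zinc-chelated β-keto ester in a 1,2-sense from the face opposite the Cα substituent, which is the known syn-selective mode for α-substituted β-keto esters with an unsaturated ketone substituent. This returns to the route at 24.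

## Further compounds

F1 | step 17 | chloro(diphenyl)silyl ether of 9 | Cl[Si](c1ccccc1)(c1ccccc1)O[C@](C)(CC(=O)OC)C=C
F2 | step 17 | mixed diphenylsilaketal of 24 and 9 | C=C(C)[C@@H]1CC(O[Si](C)(C)C(C)(C)C)=C(C(=O)OC(C)(C)C)[C@@H]([C@H](C(=O)OC(C)(C)C)[C@H](O[Si](c2ccccc2)(c2ccccc2)O[C@](C)(CC(=O)OC)C=C)C=C)C1
F3 | step 17 | seven-membered 1,3-dioxa-2-silacyclohept-5-ene (dioxasilepine) | C=C(C)[C@@H]1CC(O[Si](C)(C)C(C)(C)C)=C(C(=O)OC(C)(C)C)[C@@H]([C@H](C(=O)OC(C)(C)C)[C@@H]2O[Si](c3ccccc3)(c3ccccc3)O[C@](C)(CC(=O)OC)C=C2)C1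
F4 | step 17 | (Z)-ene-diol with free β-keto tert-butyl ester (enol) | C=C(C)[C@@H]1CC(O)=C(C(=O)OC(C)(C)C)[C@@H]([C@H](C(=O)OC(C)(C)C)[C@H](O)/C=C\[C@](C)(O)CC(=O)OC)C1
F5 | step 17 | Cβ-mono-TBS ether with free tertiary carbinol | C=C(C)[C@@H]1CC(O)=C(C(=O)OC(C)(C)C)[C@@H]([C@H](C(=O)OC(C)(C)C)[C@H](O[Si](C)(C)C(C)(C)C)/C=C\[C@](C)(O)CC(=O)OC)C1
F6 | step 17 | acylketene bearing the tertiary carbinol | C=C(C)[C@@H]1CC(=O)C(=C=O)[C@@H]([C@H](C(=O)OC(C)(C)C)[C@H](O[Si](C)(C)C(C)(C)C)/C=C\[C@](C)(O)CC(=O)OC)C1
F7 | step 17 | nine-membered (Z)-ene β-keto lactone (enol) | C=C(C)[C@@H]1CC(O)=C2C(=O)O[C@](C)(CC(=O)OC)/C=C\[C@@H](O[Si](C)(C)C(C)(C)C)[C@@H](C(=O)OC(C)(C)C)[C@H]2C1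
F8 | step 18 | Cα carboxylic acid of 30 | C=C(C)[C@@H]1CC(O[Si](C)(C)C(C)(C)C)=C2C(=O)O[C@](C)(CC(=O)OC)/C=C\[C@@H](O[Si](C)(C)C(C)(C)C)[C@@H](C(=O)O)[C@H]2C1
F9 | step 18 | Cδ-phenylselanyl γ-lactone | C=C(C)[C@@H]1CC(O[Si](C)(C)C(C)(C)C)=C2C(=O)O[C@](C)(CC(=O)OC)[C@H]([Se]c4ccccc4)[C@H]3OC(=O)[C@H]([C@@H]3O[Si](C)(C)C(C)(C)C)[C@H]2C1
F10 | step 12 | aldol carbinol as Cβ-epimer mixture | C=C(C)[C@@H]1CC(O[Si](C)(C)C(C)(C)C)=C(C(=O)OC(C)(C)C)[C@@H]([C@H](C(=O)OC(C)(C)C)C(O)C=C)C1
F11 | step 12 | Cβ vinyl ketone (α-substituted β-keto tert-butyl ester) | C=C(C)[C@@H]1CC(O[Si](C)(C)C(C)(C)C)=C(C(=O)OC(C)(C)C)[C@@H]([C@H](C(=O)OC(C)(C)C)C(=O)C=C)C1
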